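**Retrosynthetic overview**

1. Atoms are numbered 1–34 along the target SMILES. The route rests on the O28–C25(Me2)–C23(=O)–C22 edge of the oxepanone ring (C19, C21, C22, C23, C25, O28, C29): it is a 2,2-dimethylfuran-3(2H)-one that lacks only C21 and C19, and an isopropenyl group on C18 supplies both.
2. Right half: the C23 ketone, the C32 carbinol (MeMgBr) and the C16–C17 link (Julia–Kocienski, diimide) are made last. The oxepanone comes from reductive cleavage of the C22–C29 bond of a cyclobutane (C19, C21, C22, C29), and that cyclobutane from a [2+2] photocycloaddition of a 5-alkylfuranone onto the tethered isopropenyl group; C18 comes from an oxazolidinone alkylation.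
3. Left half (cis-hydroazulene, C2–C15): the C16 sulfone comes from a cycloheptenone closed by metathesis at C2=C3. C15 is set by CBS reduction at C3 and reductive allylic transposition. The cyclopentane comes from (S)-linalool (C9) by metathesis, directed epoxidation and nitrile-anion epoxide opening (C6, C12).
4. Ring order: cyclohexane and cyclobutane (step 9), oxepanone (step 10); cyclopentane (step 20), cycloheptene (step 28); the halves are joined at C16–C17 (step 36).

Key step: step 9

Remark: C23 is a carbinol from step 11 to step 38 and returns to the ketone in step 39, so 17–22 and 47–49 are carried as C23 epimers (centre left open in the SMILES); the same holds for C15 in 38, which step 30 erases.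
Remark: Bu3SnCH2OPMB is taken as a known reagent, made from commercial (tributylstannyl)methanol, NaH and 4-methoxybenzyl chloride.

**Right half**

Step 1
Reactants: 1 3-methylbut-3-enoic acid; 2 (S)-4-benzyloxazolidin-2-one
Product: 4 (S)-4-benzyl-3-(3-methylbut-3-enoyl)oxazolidin-2-one, via pivalic mixed anhydride 3 (not isolated)
Conditions: t-BuCOCl, Et3N, THF, −20 °C; then 2, LiCl, −20 °C → rt
Reagents that add atoms: none
Why: Mixed-anhydride N-acylation with LiCl/Et3N needs no strong base, so the β,γ-alkene should not move into conjugation.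

Step 2
Reactants: 4
Product: 5 (S)-4-benzyl-3-[(2R)-2-(benzyloxymethyl)-3-methylbut-3-enoyl]oxazolidin-2-one
Conditions: TiCl4, i-Pr2NEt, CH2Cl2, 0 °C; then BnOCH2Cl, 0 °C
Reagents that add atoms: benzyl chloromethyl ether, ClCOCc1ccccc1
Why: Evans alkylation of the chelated Z titanium enolate at the α-carbon, with the electrophile entering anti to the auxiliary benzyl group, sets C18 (R).

Step 3
Reactants: 5
Product: 6 (2R)-2-(benzyloxymethyl)-N-methoxy-N,3-dimethylbut-3-enamide
Conditions: MeNHOMe·HCl, AlMe3, CH2Cl2, −15 → 0 °C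
Reagents that add atoms: N,O-dimethylhydroxylamine hydrochloride, CNOC.Cl
Why: Weinreb transamidation by the aluminium amide cleaves the exocyclic imide bond without base, which keeps C18 and the β,γ-alkene in place.

Step 4
Reactants: 6; 7 (4-bromobut-1-yn-1-yl)trimethylsilane
Product: 8 (6R)-6-(benzyloxymethyl)-7-methyl-1-(trimethylsilyl)oct-7-en-1-yn-5-one
Conditions: 7, Mg, THF; then 6, THF, −20 → 0 °C; cold aq. NH4Cl
Reagents that add atoms: none
Why: Weinreb ketone synthesis, in which the magnesium chelate of the tetrahedral adduct stops over-addition and the cold buffered quench limits enolisation at C18.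

Step 5
Reactants: 8
Product: 9 2-[(2R)-1-(benzyloxy)-3-methylbut-3-en-2-yl]-2-[4-(trimethylsilyl)but-3-yn-1-yl]-1,3-dioxolane
Conditions: Me3SiOCH2CH2OSiMe3, Me3SiOTf (5 mol %), CH2Cl2, −78 → −20 °C
Reagents that add atoms: 1,2-bis(trimethylsilyloxy)ethane, C[Si](C)(C)OCCO[Si](C)(C)C
Why: Noyori ketalisation under aprotic, cold conditions masks the C32 ketone without epimerising C18 or moving the alkene.

Step 6
Reactants: 9
Product: 10 2-[(2R)-1-(benzyloxy)-3-methylbut-3-en-2-yl]-2-(but-3-yn-1-yl)-1,3-dioxolane
Conditions: K2CO3, MeOH, rt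
Reagents that add atoms: none
Why: Methanolysis of the alkynyl C–Si bond frees the terminal alkyne while ketal, benzyl ether and alkene are inert to mild base.

Step 7
Reactants: 10; 11 2-acetoxy-2-methylpropanoyl chloride
Product: 12 7-{2-[(2R)-1-(benzyloxy)-3-methylbut-3-en-2-yl]-1,3-dioxolan-2-yl}-2-methyl-3-oxohept-4-yn-2-yl acetate
Conditions: PdCl2(PPh3)2 (2 mol %), CuI (4 mol %), Et3N, THF, rt
Reagents that add atoms: none
Why: Acyl Sonogashira coupling forms the C22–C23 bond from the terminal alkyne without a strongly basic acetylide.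

Step 8
Reactants: 12
Product: 14 5-{2-[2-((2R)-1-(benzyloxy)-3-methylbut-3-en-2-yl)-1,3-dioxolan-2-yl]ethyl}-2,2-dimethylfuran-3(2H)-one, via hydroxy ynone 13 (not isolated)
Conditions: K2CO3, MeOH, 0 °C → rt
Reagents that add atoms: none
Why: Acetate methanolysis frees the tertiary alkoxide, which adds to the ynone β-carbon C29 in a 5-endo-dig oxa-Michael closure to the 3(2H)-furanone.

Step 9
Reactants: 14
Product: 15 cis-fused furanone–cyclobutane–cyclohexane photoadduct (C20 methyl cis to O28 and to C17)
Conditions: hν (350 nm, Pyrex), degassed MeCN (5 mM), rt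
Reagents that add atoms: none
Why: Intramolecular enone–alkene [2+2] photocycloaddition, in which the furanone triplet bonds through its β-carbon C29 to C19 of the tethered isopropenyl group and the 1,4-biradical (C22, C21) then collapses to the cyclobutane. The cyclohexane (C18, C19, C29, C30, C31, C32) closes in the 6-exo, fused mode and the cyclobutane (C19, C21, C22, C29) by radical recombination; the closest known reaction type is the photocycloaddition of 3(2H)-furanones and other β-alkoxy enones to alkenes held by a four-atom tether. C22 and both cis ring fusions follow from the geometry of the fused four-membered ring, which also forces O28 and the C20 methyl cis and creates quaternary C19 in the same event. C19 and C29 are relayed from C18: in the chair-like transition state the CH2OBn group should be equatorial, H18 should eclipse the alkene, and the bulkier O28–C25 flank of the furanone should take the equatorial site, so that the C20 methyl becomes axial and cis to C17. The step needs fused rather than crossed regiochemistry, which the preference for six- over seven-membered first bond formation should secure, and one alkene face, which rests on the single C18 stereocentre.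

Step 10
Reactants: 15
Product: 16 trans-fused 6-(benzyloxymethyl)-2,2,5a-trimethyloctahydro-1-benzoxepin-3-one 7-ethylene ketal (1-benzoxepine locants; H29 axial)
Conditions: SmI2 (2.5 equiv), HMPA, t-BuOH, THF, −78 → −40 °C
Reagents that add atoms: none
Why: Reductive scission of a cyclobutyl ketone: the C23 ketyl cleaves the strained C22–C29 bond (rather than C21–C22, which would give a primary radical) to a samarium enolate and an α-alkoxy tertiary radical, which should take up hydrogen on the axial face anti to the axial C20 methyl and so give the trans ring fusion.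

Step 11
Reactants: 16
Product: 17 C23 carbinol of 16 (epimers at C23)
Conditions: NaBH4, MeOH, 0 °C
Reagents that add atoms: none
Why: Borohydride reduction masks the C23 ketone as a carbinol before organometallic addition at C32, and the new centre is erased in step 39.

Step 12
Reactants: 17
Product: 18 C32 ketone: 6-(benzyloxymethyl)-3-hydroxy-2,2,5a-trimethyloctahydro-1-benzoxepin-7-one
Conditions: PPTS, acetone–H2O, 55 °C
Reagents that add atoms: water, O
Why: Acid-catalysed ketal hydrolysis frees the C32 ketone, and since equatorial C17 is the thermodynamic arrangement at C18, enolisation should not scramble it.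

Step 13
Reactants: 18
Product: 19 C32 tertiary alcohol (C33 methyl equatorial; O34 axial and cis to the C20 methyl)
Conditions: MeMgBr (4 equiv), THF, −78 → 0 °C
Reagents that add atoms: methylmagnesium bromide, C[Mg]Br
Why: Grignard addition along the equatorial trajectory, because the axial C20 methyl blocks axial attack, should give the axial hydroxyl and equatorial methyl at C32.

Step 14
Reactants: 19
Product: 20 bis(triethylsilyl) ether of 19 (O at C23 and C32)
Conditions: Et3SiOTf, 2,6-lutidine, CH2Cl2, 0 °C → rt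
Reagents that add atoms: triethylsilyl trifluoromethanesulfonate, CC[Si](CC)(CC)OS(=O)(=O)C(F)(F)F
Why: The silyl triflate is reactive enough for the hindered secondary and the axial tertiary hydroxyl, which must be capped to prevent retro-aldol of the later β-oxy aldehyde.

Step 15
Reactants: 20
Product: 21 C17 primary alcohol
Conditions: H2 (1 atm), Pd/C, EtOAc, rt
Reagents that add atoms: none
Why: Hydrogenolysis of the benzyl ether, with the silyl ethers stable in ethyl acetate.

Step 16
Reactants: 21
Product: 22 C17 aldehyde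
Conditions: Dess–Martin periodinane, NaHCO3, CH2Cl2, rt
Reagents that add atoms: none
Why: Buffered Dess–Martin oxidation should give the aldehyde without epimerising C18 or eliminating the β-silyloxy group.

**Left half**

Step 17
Reactants: 23 geraniol
Product: 24 (2S,3S)-2,3-epoxygeraniol
Conditions: Ti(OiPr)4 (5 mol %), L-(+)-diethyl tartrate (7 mol %), t-BuOOH, 4 Å MS, CH2Cl2, −20 °C
Reagents that add atoms: tert-butyl hydroperoxide, CC(C)(C)OO
Why: Sharpless asymmetric epoxidation, in which the L-tartrate catalyst selects the face of the allylic alcohol that gives the (2S,3S) epoxide and thereby the future C9.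

Step 18
Reactants: 24
Product: 25 2,3-epoxygeranyl iodide (configuration of 24)
Conditions: I2, PPh3, imidazole, CH2Cl2, 0 °C
Reagents that add atoms: iodine, II
Why: Appel-type iodination of the primary alcohol leaves the epoxide untouched.

Step 19
Reactants: 25
Product: 26 (S)-linalool, (S)-3,7-dimethylocta-1,6-dien-3-ol
Conditions: Zn, AcOH (2 equiv), EtOH, 40 °C
Reagents that add atoms: none
Why: Reductive fragmentation, in which zinc insertion into the C–I bond and β-elimination open the epoxide to the tertiary allylic alcohol without touching the C–O bond at the stereocentre.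

Step 20
Reactants: 26
Product: 27 (S)-1-methylcyclopent-2-en-1-ol
Conditions: second-generation Grubbs catalyst (0.5 mol %), CH2Cl2, 40 °C
Reagents that add atoms: none
Why: Ring-closing metathesis of the 1,6-diene closes the cyclopentene (C5, C6, C7, C8, C9) with loss of isobutene and does not involve the carbinol centre.

Step 21
Reactants: 27
Product: 28 cis-2,3-epoxy-1-methylcyclopentan-1-ol (epoxide syn to OH)
Conditions: VO(acac)2 (2 mol %), t-BuOOH, CH2Cl2, 0 °C → rt
Reagents that add atoms: tert-butyl hydroperoxide, CC(C)(C)OO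
Why: Hydroxyl-directed epoxidation delivers oxygen syn to the tertiary OH, which is also the face anti to the methyl group.

Step 22
Reactants: 28
Product: 29 2-(2,3-dihydroxy-3-methylcyclopentyl)-2-methylpropanenitrile (hydroxyls cis; C6–C12 bond trans to both)
Conditions: i-PrCN, LiN(i-Pr)2 (3.3 equiv), THF, −78 °C; then 28, −78 → 45 °C
Reagents that add atoms: isobutyronitrile, CC(C)C#N
Why: SN2 opening of the epoxide by the nitrile-stabilised tertiary carbanion at C6, the carbon remote from the quaternary carbinol, with inversion sets C6 and builds the C6–C12 bond.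

Step 23
Reactants: 29
Product: 30 2-(3-hydroxy-3-methyl-2-oxocyclopentyl)-2-methylpropanenitrile
Conditions: IBX, DMSO, rt
Reagents that add atoms: none
Why: IBX oxidises the secondary alcohol of a 1,2-diol to the ketol without C–C cleavage and leaves the tertiary alcohol.

Step 24
Reactants: 30
Product: 31 triethylsilyl ether of 30
Conditions: Et3SiOTf, 2,6-lutidine, CH2Cl2, −78 → −20 °C
Reagents that add atoms: triethylsilyl trifluoromethanesulfonate, CC[Si](CC)(CC)OS(=O)(=O)C(F)(F)F
Why: At low temperature O-silylation of the tertiary alcohol should outrun enolisation of the hindered ketone.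

Step 25
Reactants: 31
Product: 32 2-methyl-2-[3-methyl-2-methylene-3-(triethylsilyloxy)cyclopentyl]propanenitrile
Conditions: Zn, CH2Br2, TiCl4, THF–CH2Cl2, 0 °C → rt
Reagents that add atoms: dibromomethane, BrCBr
Why: Takai–Lombardo methylenation is non-basic, so C6 next to the ketone should not epimerise, and it copes with hindered ketones.

Step 26
Reactants: 32
Product: 34 2-[2-allyl-3-methyl-3-(triethylsilyloxy)cyclopentyl]-2-methylpropanenitrile (allyl, C9 methyl and C12 all cis), via B-alkyl-9-BBN adduct 33 (not isolated)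
Conditions: 9-BBN, THF, 0 °C → rt; then CH2=CHBr, PdCl2(dppf) (5 mol %), aq. K3PO4, DMF, rt
Reagents that add atoms: vinyl bromide, C=CBr
Why: Anti-Markovnikov hydroboration from the face anti to the C6 tert-alkyl group and the C9 methyl should set C5 with C4 cis to C12, and B-alkyl Suzuki–Miyaura coupling converts the borane into the allyl group.

Step 27
Reactants: 34
Product: 36 1-[2-allyl-3-methyl-3-(triethylsilyloxy)cyclopentyl]-1,1-dimethyl isopropenyl ketone (C15 ketone), via N-H ketimine 35 (not isolated)
Conditions: 2-bromopropene, t-BuLi, Et2O, −78 °C; then 34, −78 → 0 °C; aq. AcOH–NaOAc, rt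
Reagents that add atoms: 2-bromopropene, CC(Br)=C; water, O
Why: Alkenyllithium addition to the non-enolisable nitrile stops at the imine anion, whose hydrolysis gives the isopropenyl ketone.

Step 28
Reactants: 36
Product: 37 cis-fused hydroazulenone (C15 ketone, C2=C3 alkene, C9 OSiEt3)
Conditions: second-generation Grubbs catalyst (5 mol %), toluene (2 mM), 80 °C
Reagents that add atoms: none
Why: Ring-closing metathesis between the allyl group and the methacryloyl alkene forms the trisubstituted C2=C3 bond and the seven-membered ring, helped by the gem-dimethyl group and the cis disposition of the two arms.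

Step 29
Reactants: 37
Product: 38 C15 tertiary allylic alcohol bearing CH2OPMB (C15 epimers)
Conditions: Bu3SnCH2OPMB, n-BuLi, THF, −78 °C; then 37, −78 °C
Reagents that add atoms: tributyl{[(4-methoxybenzyl)oxy]methyl}stannane, CCCC[Sn](CCCC)(CCCC)COCc1ccc(OC)cc1
Why: Tin–lithium exchange gives the α-alkoxymethyllithium, which adds 1,2 to the hindered enone and installs C16; the carbinol configuration is irrelevant.

Step 30
Reactants: 38
Product: 39 transposed enone (C3 ketone, C2=C15 alkene carrying CH2OPMB)
Conditions: pyridinium chlorochromate (C5H5NH)[CrO3Cl], 4 Å MS, CH2Cl2, rt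
Reagents that add atoms: pyridinium chlorochromate, c1cc[nH+]cc1.[O-][Cr](=O)(=O)Cl
Why: Dauben–Babler oxidative transposition, a [3,3] shift of the tertiary allylic chromate ester followed by oxidation, gives the C3 ketone and the C2=C15 double bond.

Step 31
Reactants: 39
Product: 40 C3 allylic alcohol (OH on the face of the cyclopentane ring, anti to H5 and H6)
Conditions: (S)-2-methyl-CBS-oxazaborolidine (20 mol %), BH3·SMe2, THF, −30 °C
Reagents that add atoms: none
Why: Corey–Bakshi–Shibata reduction, in which the tetrasubstituted alkenyl group acts as the large substituent and the (S)-catalyst should deliver hydride to the C3 face syn to H5 and H6.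

Step 32
Reactants: 40
Product: 43 cis-hydroazulene PMB ether (C2=C3 alkene; H15 cis to H5 and H6), via allylic sulfonylhydrazine 41 (not isolated), via allylic diazene 42 (not isolated)
Conditions: 2-nitrobenzenesulfonylhydrazide, PPh3, DEAD, N-methylmorpholine, −30 °C → rt
Reagents that add atoms: none
Why: Myers reductive transposition: Mitsunobu inversion at C3, loss of sulfinic acid and suprafacial retro-ene loss of N2 deliver hydrogen to C15 on the face of the C3–N bond and move the alkene to C2=C3, so C15 is set by chirality transfer from C3.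

Step 33
Reactants: 43
Product: 44 C16 primary alcohol
Conditions: DDQ, CH2Cl2–pH 7 buffer, 0 °C
Reagents that add atoms: none
Why: Oxidative cleavage of the 4-methoxybenzyl ether leaves the silyl ether and the trisubstituted alkene.

Step 34
Reactants: 44
Product: 45 C16 1-phenyl-1H-tetrazol-5-yl sulfide
Conditions: 1-phenyl-1H-tetrazole-5-thiol, PPh3, DIAD, THF, 0 °C → rt
Reagents that add atoms: 1-phenyl-1H-tetrazole-5-thiol, Sc1nnnn1-c1ccccc1
Why: Mitsunobu thioetherification of the primary alcohol.

Step 35
Reactants: 45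
Product: 46 C16 1-phenyl-1H-tetrazol-5-yl sulfone
Conditions: (NH4)6Mo7O24·4H2O (10 mol %), 30% H2O2, EtOH, 0 °C → rt
Reagents that add atoms: hydrogen peroxide, OO
Why: Molybdate-catalysed peroxide oxidation of sulfide to sulfone is chemoselective over the trisubstituted alkene.

**Union and end game**

Step 36
Reactants: 46; 22
Product: 47 coupled (E)-C16=C17 alkene, tris(triethylsilyl) ether
Conditions: KN(SiMe3)2, DME, −60 °C; then 22, −60 °C → rt
Reagents that add atoms: none
Why: Julia–Kocienski olefination, in which addition of the sulfonyl carbanion to the aldehyde, Smiles rearrangement and loss of SO2 and tetrazolate form C16=C17; the alkene geometry is of no consequence.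

Step 37
Reactants: 47
Product: 48 saturated C16–C17 tris(triethylsilyl) ether
Conditions: TsNHNH2, NaOAc, DME–H2O, 85 °C
Reagents that add atoms: none
Why: Diimide reduces the disubstituted C16=C17 alkene much faster than the trisubstituted ring alkene C2=C3.

Step 38
Reactants: 48
Product: 49 triol (C9, C23, C32 hydroxyls)
Conditions: Bu4NF, THF, rt → 50 °C
Reagents that add atoms: none
Why: Fluoride cleaves the three triethylsilyl ethers.

Step 39
Reactants: 49
Product: 50 CNP0194989.3
Conditions: Dess–Martin periodinane, NaHCO3, CH2Cl2, rt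
Reagents that add atoms: none
Why: Only the secondary C23 carbinol can be oxidised, since the two tertiary alcohols and the alkene are inert.

**Compound list**

1 | 3-methylbut-3-enoic acid | CC(=C)CC(=O)O | starting material
2 | (S)-4-benzyloxazolidin-2-one | O=C1N[C@@H](Cc2ccccc2)CO1 | starting material
3 | 3-methylbut-3-enoic pivalic anhydride | CC(=C)CC(=O)OC(=O)C(C)(C)C | intermediate (not isolated)
4 | (S)-4-benzyl-3-(3-methylbut-3-enoyl)oxazolidin-2-one | CC(=C)CC(=O)N1[C@@H](Cc2ccccc2)COC1=O | intermediate
5 | alkylated imide, C18 (R) | CC(=C)[C@H](COCc1ccccc1)C(=O)N1[C@@H](Cc2ccccc2)COC1=O | intermediate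
6 | Weinreb amide | CC(=C)[C@H](COCc1ccccc1)C(=O)N(C)OC | intermediate
7 | (4-bromobut-1-yn-1-yl)trimethylsilane | C[Si](C)(C)C#CCCBr | starting material
8 | silylated ynyl ketone | CC(=C)[C@H](COCc1ccccc1)C(=O)CCC#C[Si](C)(C)C | intermediate
9 | dioxolane of 8 | CC(=C)[C@H](COCc1ccccc1)C1(CCC#C[Si](C)(C)C)OCCO1 | intermediate
10 | terminal alkyne | CC(=C)[C@H](COCc1ccccc1)C1(CCC#C)OCCO1 | intermediate
11 | 2-acetoxy-2-methylpropanoyl chloride | CC(=O)OC(C)(C)C(Cl)=O | starting material
12 | acetoxy ynone | CC(=C)[C@H](COCc1ccccc1)C1(CCC#CC(=O)C(C)(C)OC(C)=O)OCCO1 | intermediate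
13 | hydroxy ynone | CC(=C)[C@H](COCc1ccccc1)C1(CCC#CC(=O)C(C)(C)O)OCCO1 | intermediate (not isolated)
14 | furanone photosubstrate | O=C1C=C(CCC2(OCCO2)[C@@H](COCc3ccccc3)C(C)=C)OC1(C)C | intermediate
15 | photoadduct | c1ccccc1COC[C@H]1[C@]2(C)C[C@H]3C(=O)C(C)(C)O[C@]32CCC14OCCO4 | intermediate
16 | trans-fused oxepanone ketal | c1ccccc1COC[C@H]1[C@]2(C)CCC(=O)C(C)(C)O[C@H]2CCC13OCCO3 | intermediate
17 | C23 carbinol ketal | c1ccccc1COC[C@H]1[C@]2(C)CCC(O)C(C)(C)O[C@H]2CCC13OCCO3 | intermediate
18 | C23 carbinol, C32 ketone | c1ccccc1COC[C@H]1[C@]2(C)CCC(O)C(C)(C)O[C@H]2CCC1=O | intermediate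
19 | C23, C32 diol | c1ccccc1COC[C@H]1[C@]2(C)CCC(O)C(C)(C)O[C@H]2CC[C@@]1(C)O | intermediate
20 | bis(triethylsilyl) ether | c1ccccc1COC[C@H]1[C@]2(C)CCC(O[Si](CC)(CC)CC)C(C)(C)O[C@H]2CC[C@@]1(C)O[Si](CC)(CC)CC | intermediate
21 | C17 alcohol | OC[C@H]1[C@]2(C)CCC(O[Si](CC)(CC)CC)C(C)(C)O[C@H]2CC[C@@]1(C)O[Si](CC)(CC)CC | intermediate
22 | C17 aldehyde | O=C[C@H]1[C@]2(C)CCC(O[Si](CC)(CC)CC)C(C)(C)O[C@H]2CC[C@@]1(C)O[Si](CC)(CC)CC | intermediate
23 | geraniol | CC(C)=CCC/C(C)=C/CO | starting material
24 | (2S,3S)-2,3-epoxygeraniol | CC(C)=CCC[C@]1(C)O[C@H]1CO | intermediate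
25 | 2,3-epoxygeranyl iodide | CC(C)=CCC[C@]1(C)O[C@H]1CI | intermediate
26 | (S)-linalool | C=C[C@@](C)(O)CCC=C(C)C | intermediate
27 | (S)-1-methylcyclopent-2-en-1-ol | C[C@@]1(O)C=CCC1 | intermediate
28 | cis-epoxy alcohol | C[C@]1(O)CC[C@H]2O[C@@H]12 | intermediate
29 | nitrile diol | C[C@]1(O)CC[C@@H]([C@H]1O)C(C)(C)C#N | intermediate
30 | ketol nitrile | C[C@]1(O)CC[C@@H](C1=O)C(C)(C)C#N | intermediate
31 | silylated ketol nitrile | C[C@]1(O[Si](CC)(CC)CC)CC[C@@H](C1=O)C(C)(C)C#N | intermediate
32 | methylene nitrile | C[C@]1(O[Si](CC)(CC)CC)CC[C@@H](C1=C)C(C)(C)C#N | intermediate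
33 | B-alkyl-9-BBN adduct | C[C@]1(O[Si](CC)(CC)CC)CC[C@@H]([C@@H]1CB1C2CCCC1CCC2)C(C)(C)C#N | intermediate (not isolated)
34 | allyl nitrile | C[C@]1(O[Si](CC)(CC)CC)CC[C@@H]([C@@H]1CC=C)C(C)(C)C#N | intermediate
35 | N-H ketimine | C[C@]1(O[Si](CC)(CC)CC)CC[C@@H]([C@@H]1CC=C)C(C)(C)C(=N)C(C)=C | intermediate (not isolated)
36 | isopropenyl ketone | C[C@]1(O[Si](CC)(CC)CC)CC[C@@H]([C@@H]1CC=C)C(C)(C)C(=O)C(C)=C | intermediate
37 | cis-hydroazulenone | CC1=CC[C@H]2[C@H](CC[C@]2(C)O[Si](CC)(CC)CC)C(C)(C)C1=O | intermediate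
38 | C15 tertiary allylic alcohol | CC1=CC[C@H]2[C@H](CC[C@]2(C)O[Si](CC)(CC)CC)C(C)(C)C1(O)COCc1ccc(OC)cc1 | intermediate
39 | transposed enone | CC1=C(COCc3ccc(OC)cc3)C(C)(C)[C@H]2CC[C@](C)(O[Si](CC)(CC)CC)[C@H]2CC1=O | intermediate
40 | C3 allylic alcohol | CC1=C(COCc3ccc(OC)cc3)C(C)(C)[C@H]2CC[C@](C)(O[Si](CC)(CC)CC)[C@H]2C[C@H]1O | intermediate
41 | allylic sulfonylhydrazine | CC1=C(COCc3ccc(OC)cc3)C(C)(C)[C@H]2CC[C@](C)(O[Si](CC)(CC)CC)[C@H]2C[C@@H]1N(N)S(=O)(=O)c1ccccc1[N+](=O)[O-] | intermediate (not isolated)
42 | allylic diazene | CC1=C(COCc3ccc(OC)cc3)C(C)(C)[C@H]2CC[C@](C)(O[Si](CC)(CC)CC)[C@H]2C[C@@H]1N=N | intermediate (not isolated)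
43 | hydroazulene PMB ether | CC1=CC[C@H]2[C@H](CC[C@]2(C)O[Si](CC)(CC)CC)C(C)(C)[C@@H]1COCc1ccc(OC)cc1 | intermediate
44 | C16 alcohol | CC1=CC[C@H]2[C@H](CC[C@]2(C)O[Si](CC)(CC)CC)C(C)(C)[C@@H]1CO | intermediate
45 | C16 tetrazolyl sulfide | CC1=CC[C@H]2[C@H](CC[C@]2(C)O[Si](CC)(CC)CC)C(C)(C)[C@@H]1CSc1nnnn1-c1ccccc1 | intermediate
46 | C16 tetrazolyl sulfone | CC1=CC[C@H]2[C@H](CC[C@]2(C)O[Si](CC)(CC)CC)C(C)(C)[C@@H]1CS(=O)(=O)c1nnnn1-c1ccccc1 | intermediate
47 | coupled (E)-alkene | CC1=CC[C@H]2[C@H](CC[C@]2(C)O[Si](CC)(CC)CC)C(C)(C)[C@@H]1/C=C/[C@H]1[C@]2(C)CCC(O[Si](CC)(CC)CC)C(C)(C)O[C@H]2CC[C@@]1(C)O[Si](CC)(CC)CC | intermediate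
48 | saturated tris(silyl) ether | CC1=CC[C@H]2[C@H](CC[C@]2(C)O[Si](CC)(CC)CC)C(C)(C)[C@@H]1CC[C@H]1[C@]2(C)CCC(O[Si](CC)(CC)CC)C(C)(C)O[C@H]2CC[C@@]1(C)O[Si](CC)(CC)CC | intermediate
49 | triol | CC1=CC[C@H]2[C@H](CC[C@]2(C)O)C(C)(C)[C@@H]1CC[C@H]1[C@]2(C)CCC(O)C(C)(C)O[C@H]2CC[C@@]1(C)O | intermediate
50 | CNP0194989.3 | CC1=CC[C@H]2[C@H](CC[C@]2(C)O)C(C)(C)[C@@H]1CC[C@H]1[C@]2(C)CCC(=O)C(C)(C)O[C@H]2CC[C@@]1(C)O | target

**Counts**

Total steps: 39 (16 for aldehyde 22, 19 for sulfone 46, 4 after the union).
Longest linear sequence: 23 steps (geraniol 23 → 50, steps 17–35 and 36–39).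

**Steps most likely to fail**

Step 9. The furanone triplet may add to the other face of the isopropenyl group, because the relay from C18 alone is weak, and this would give the C19/C29-epimeric series; first bonding at C21 would give crossed adducts. Fallback: C18 becomes epimerisable once the C32 ketone is unveiled, and equatorial C17 is the stable arrangement there, so an intrinsic preference for the other face can be used in the mirror-image sense. Setting out from 1, acylation of (R)-4-benzyloxazolidin-2-one through anhydride 3 should give the (R)-imide F1. The chemistry of steps 2–8 would then give the (S)-alkylated imide F2, the (S)-Weinreb amide F3, the (S)-ynyl ketone F4, its dioxolane F5, the terminal alkyne F6, the acetoxy ynone F7, the hydroxy ynone F8 and the enantiomeric furanone F9. Irradiation should then deliver the 18-epi photoadduct F10, which has C19, C22 and C29 as in 15. SmI2 cleavage would give the 18-epi oxepanone F11 and NaBH4 the 18-epi carbinol F12. Ketal hydrolysis under equilibrating conditions (aq. HCl–THF, or K2CO3–MeOH afterwards) would pass through the 18-epi hydroxy ketone F13, which should epimerise at C18 to 18, where the route is rejoined.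

Step 10. The ketyl may instead cleave the better-aligned exocyclic C21–C22 bond, expel O28 from C25 as in α-alkoxy ketone reduction, or over-reduce the product; hydrogen may also reach C29 from the wrong face. Fallback: open the donor–acceptor cyclobutane heterolytically. From 15, BF3·OEt2 (0.2 equiv, CH2Cl2, −78 → −20 °C) should ionise the C22–C29 bond, with O28 as donor and the C23 ketone as acceptor, and proton loss from C30 would give the ring-expanded C29=C30 enol ether F14. Hydrogenation (H2, Pd/C, pyridine, EtOAc, which spares the benzyl ether) from the face anti to the axial C20 methyl should return 16.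

Step 36. The sulfonyl carbanion sits next to C15 and the quaternary C12, and the aldehyde is hindered and enolisable, so addition may be slow and enolisation or sulfone self-condensation may take over. Fallback: form the C16–C17 bond by organolithium addition and remove the oxygen by radical deoxygenation. From 44, I2/PPh3/imidazole would give the C16 iodide F15. Lithium–iodine exchange (t-BuLi, Et2O, −78 °C) and addition to aldehyde 22 would give the C17 carbinol F16. NaH/CS2/MeI would give the xanthate F17, and Bu3SnH/AIBN (toluene, 90 °C) should give 48 directly, so step 37 is not needed.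

**Further compounds**

F1 | step 9 | (R)-4-benzyl-3-(3-methylbut-3-enoyl)oxazolidin-2-one | CC(=C)CC(=O)N1[C@H](Cc2ccccc2)COC1=O
F2 | step 9 | (R)-4-benzyl-3-[(2S)-2-(benzyloxymethyl)-3-methylbut-3-enoyl]oxazolidin-2-one | CC(=C)[C@@H](COCc1ccccc1)C(=O)N1[C@H](Cc2ccccc2)COC1=O
F3 | step 9 | (2S)-2-(benzyloxymethyl)-N-methoxy-N,3-dimethylbut-3-enamide | CC(=C)[C@@H](COCc1ccccc1)C(=O)N(C)OC
F4 | step 9 | enantiomer of ynyl ketone 8 | CC(=C)[C@@H](COCc1ccccc1)C(=O)CCC#C[Si](C)(C)C
F5 | step 9 | enantiomer of dioxolane 9 | CC(=C)[C@@H](COCc1ccccc1)C1(CCC#C[Si](C)(C)C)OCCO1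
F6 | step 9 | enantiomer of alkyne 10 | CC(=C)[C@@H](COCc1ccccc1)C1(CCC#C)OCCO1
F7 | step 9 | enantiomer of acetoxy ynone 12 | CC(=C)[C@@H](COCc1ccccc1)C1(CCC#CC(=O)C(C)(C)OC(C)=O)OCCO1
F8 | step 9 | enantiomer of hydroxy ynone 13 | CC(=C)[C@@H](COCc1ccccc1)C1(CCC#CC(=O)C(C)(C)O)OCCO1
F9 | step 9 | enantiomer of furanone 14 | O=C1C=C(CCC2(OCCO2)[C@H](COCc3ccccc3)C(C)=C)OC1(C)C
F10 | step 9 | 18-epi photoadduct | c1ccccc1COC[C@@H]1[C@]2(C)C[C@H]3C(=O)C(C)(C)O[C@]32CCC14OCCO4
F11 | step 9 | 18-epi oxepanone ketal | c1ccccc1COC[C@@H]1[C@]2(C)CCC(=O)C(C)(C)O[C@H]2CCC13OCCO3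
F12 | step 9 | 18-epi C23 carbinol ketal | c1ccccc1COC[C@@H]1[C@]2(C)CCC(O)C(C)(C)O[C@H]2CCC13OCCO3
F13 | step 9 | 18-epi hydroxy ketone | c1ccccc1COC[C@@H]1[C@]2(C)CCC(O)C(C)(C)O[C@H]2CCC1=O
F14 | step 10 | ring-expanded C29=C30 enol ether | c1ccccc1COC[C@H]1[C@]2(C)CCC(=O)C(C)(C)OC2=CCC13OCCO3
F15 | step 36 | C16 iodide | CC1=CC[C@H]2[C@H](CC[C@]2(C)O[Si](CC)(CC)CC)C(C)(C)[C@@H]1CI
F16 | step 36 | C17 carbinol (C17 epimers) | CC1=CC[C@H]2[C@H](CC[C@]2(C)O[Si](CC)(CC)CC)C(C)(C)[C@@H]1CC(O)[C@H]1[C@]2(C)CCC(O[Si](CC)(CC)CC)C(C)(C)O[C@H]2CC[C@@]1(C)O[Si](CC)(CC)CC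
F17 | step 36 | C17 S-methyl xanthate | CC1=CC[C@H]2[C@H](CC[C@]2(C)O[Si](CC)(CC)CC)C(C)(C)[C@@H]1CC(OC(=S)SC)[C@H]1[C@]2(C)CCC(O[Si](CC)(CC)CC)C(C)(C)O[C@H]2CC[C@@]1(C)O[Si](CC)(CC)CC
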